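The earlier runs and the new flask are calculated with constants of no real substance, noise included.

Turning target into isomer of the product leaves their sum unchanged, so the share r of isomer in that sum can be followed even though Thursday's three readings add to 43.0% at 3.00 h.

in all of them: starting material 21 mM; partner 31.5 mM; free catalyst 42 µM

| flask | second catalyst | remark | time |
|---|---|---|---|
| Thursday's | 0.53 mM | the very flask that is asked about, followed so far |  |
| Sunday's | 0.80 mM | run made earlier |  |
| flask | 0.53 mM |  | 12 d |

Thursday's run (percent of the starting material charged)

| time / h | isomer of the product / % | target / % | starting material / % |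
|---|---|---|---|
| 3.00 | 2 | 13 | 28 |
| 4.00 | 3 | 19 | 24 |
| 6.00 | 11 | 20 | 16 |
| 10.0 | 18 | 25 | 9 |
| 15.0 | 19 | 33 | 7 |
| 25.0 | 27 | 30 | 3 |
| 30.0 | 27 | 32 | 4 |

Sunday's run (percent of the starting material charged)

| time / d | isomer of the product / % | target / % | starting material / % |
|---|---|---|---|
| 0.625 | 27 | 38 | 4 |
| 1.67 | 29 | 39 | 2 |
| 3.00 | 36 | 38 | 0 |
| 5.00 | 35 | 36 | 2 |
| 8.00 | 33 | 40 | 2 |
| 10.0 | 37 | 36 | 0 |
| 12.0 | 30 | 37 | 2 |

(standard deviation of a reading: 2 percentage points)

* share of isomer of the product in isomer of the product plus target at 40 min
* share of isomer of the product in isomer of the product plus target at 12 d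



In the first hours of Thursday's flask starting material falls quickly, to 28% at 3.00 h, and the target is young: r reads 13.3% there. By 6.00 h r reads 35.5%. Sunday's flask, with more second catalyst and the same free catalyst, shows the end of this climb: its readings pooled give a share s of 46.2%.

Taking Thursday's climb towards s as exponential, the reading at 6.00 h gives a rate λ of 0.243 /h. Its time, 4.11 h, is far shorter than 12 d, so my reckoning for Thursday's flask at 12 d is s. The early share per hour g, the share r of Thursday's flask at 3.00 h divided by that time, is 0.0444 /h: a reading with the scatter of its two readings, taken at this charge of free catalyst and assumed proportional to that charge, which no run varies. Taking r as proportional to time up to that reading, my reckoning at 40 min is 2.96%.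

The forecast gives 4% and 46%, the early figure above mine; of Sunday's flat share it says “This looks like target/isomer equilibrium”.

The flask gives 4.62% at 40 min and 45.2% at 12 d.

    free catalyst → spent catalyst (k = 0.0916 /h)
    open intermediate → decomposed reagent (k = 0.0712 /h)
    second catalyst + open intermediate ⇌ catalyst intermediate (K = 1.80 /M, k = 3140 /M/h)
    target + free catalyst ⇌ isomer of the product + free catalyst, rate k4*[free catalyst]*[target] forward; the back reaction follows from the equilibrium constant (K = 1.19, k = 5070 /M/h)
    starting material + free catalyst ⇌ free catalyst + open intermediate (K = 2.30, k = 21700 /M/h)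
    partner + catalyst intermediate → second catalyst + target (k = 5510 /M/h)

The constant of the isomer step corresponds to a share of 54.3%, above the flask's 45.2%, and free catalyst there stands at 0%. Read back from the flask's share at 40 min, g is 0.0692 /h, above the 0.0444 /h from the readings. A neighbouring flask is charged with 0.017 mM of free catalyst, its other charges unchanged. Scaled to that charge, g becomes 0.0280 /h and gives 1.87% at 40 min; the neighbour shows 1.87%. At 12 d the neighbour holds 41.4% target and 17.3% isomer, a share of 29.4%.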